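**Remark on the chemistry:** positions are given with carotenoid locants (C1–C15 from the acyclic end, C15'–C1' to the ring). Compounds 2 and 16 and the (E)-C5 cyanophosphonate are taken as purchasable. All polyenes are handled under argon in dim light.

## Retrosynthetic overview

1. The last C–C bond is C12–C13 (step 28): pentaenyl iodide 15 (C1–C12) is joined to the methyl-capped polyenyne 35 (C13–C7' plus ring) by one-pot hydrozirconation, zinc transmetalation and palladium coupling; the two silyl ethers are then removed.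
2. Enabling feature: C13 carries a CH3 group and sits in the (E)-trisubstituted C13=C14 alkene, bonded through C12 to the (E)-C11=C12 alkene. The C12–C13(CH3)=C14 unit is what syn H–Zr addition to a CH3–C13≡C14 alkyne and stereoretentive coupling at C13 deliver, so the right half needs only a but-2-ynyl cap, and the methyl group steers Zr to C13.
3. Both polyene arms grow by repeated Horner–Wadsworth–Emmons (HWE) olefination with a C5 cyanophosphonate and nitrile-to-aldehyde reduction. The C12 iodide comes from Takai olefination; the C13–C15 cap comes from phosphonate 34.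
4. C2 is set by auxiliary-controlled hydroxymethylation (6); the C1 carbinol is made from the acyl carbon with MeMgBr.
5. The only ring (carbocycle C1'–C6') is bought as enone 16; no ring is formed. C2' is set by rhodium-catalysed asymmetric vinyl addition to dienone 17. C6' is relayed from it by Luche reduction and a suprafacial Still–Wittig shift, which also places C4'=C5'.

Key step: step 28

## Route

### Left half (C1–C12)

Step 1
Reactants: 1 (R)-4-benzyloxazolidin-2-one; 2 5-methylhex-4-enoic acid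
Product: 4 (R)-4-benzyl-3-(5-methylhex-4-enoyl)oxazolidin-2-one, via mixed pivalic anhydride 3 (not isolated)
Conditions: 2, t-BuCOCl, Et3N, THF, −20 °C; then LiCl, 1, −20 °C → rt
Reagents that add atoms: pivaloyl chloride, CC(C)(C)C(=O)Cl (in 3 only)
Why: mixed-anhydride N-acylation of the LiCl-activated oxazolidinone installs the auxiliary, and no stereocentre is formed.

Step 2
Reactants: 4 (R)-4-benzyl-3-(5-methylhex-4-enoyl)oxazolidin-2-one
Product: 6 (R)-4-benzyl-3-[(S)-2-(hydroxymethyl)-5-methylhex-4-enoyl]oxazolidin-2-one, via chlorotitanium (Z)-enolate 5 (not isolated)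
Conditions: TiCl4, i-Pr2NEt, CH2Cl2, 0 °C; then 1,3,5-trioxane, TiCl4, 0 °C
Reagents that add atoms: 1,3,5-trioxane, C1OCOCO1; titanium tetrachloride, Cl[Ti](Cl)(Cl)Cl (in 5 only)
Why: Evans-type titanium-enolate hydroxymethylation, in which the chelated (Z)-enolate is attacked by TiCl4-activated formaldehyde on the face opposite the benzyl group, so the (R)-auxiliary should give the (S)-centre that becomes C2; the enolate should outcompete the isolated trisubstituted alkene for the electrophile.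

Step 3
Reactants: 6 (R)-4-benzyl-3-[(S)-2-(hydroxymethyl)-5-methylhex-4-enoyl]oxazolidin-2-one
Product: 7 methyl (S)-2-(hydroxymethyl)-5-methylhex-4-enoate
Conditions: MeMgBr, MeOH, CH2Cl2, 0 °C
Reagents that add atoms: methanol, CO
Why: transesterification with bromomagnesium methoxide cleaves the exocyclic imide carbonyl under conditions mild enough to avoid epimerisation and retro-aldol loss of formaldehyde, and the auxiliary is recovered.

Step 4
Reactants: 7 methyl (S)-2-(hydroxymethyl)-5-methylhex-4-enoate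
Product: 8 (S)-3-methyl-2-(3-methylbut-2-en-1-yl)butane-1,3-diol
Conditions: MeMgBr (excess), THF, −20 → 0 °C
Reagents that add atoms: methylmagnesium bromide, C[Mg]Br
Why: double Grignard addition to the ester builds the C1 dimethylcarbinol, and the β-alkoxide formed first should disfavour enolisation of the ketone intermediate so that C2 is kept.

Step 5
Reactants: 8 (S)-3-methyl-2-(3-methylbut-2-en-1-yl)butane-1,3-diol
Product: 9 bis(triethylsilyl) ether of 8
Conditions: Et3SiOTf, 2,6-lutidine, CH2Cl2, −78 → 0 °C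
Reagents that add atoms: triethylsilyl trifluoromethanesulfonate, CC[Si](CC)(CC)OS(=O)(=O)C(F)(F)F
Why: silyl triflate and lutidine silylate both hydroxyl groups, the hindered tertiary one included (silyl ether formation).

Step 6
Reactants: 9 bis(triethylsilyl) ether of 8
Product: 10 (R)-5-methyl-2-[2-(triethylsilyloxy)propan-2-yl]hex-4-enal
Conditions: (COCl)2, DMSO, CH2Cl2, −78 → −30 °C; then Et3N, → 0 °C
Reagents that add atoms: none
Why: under Swern conditions a primary triethylsilyl ether is cleaved and oxidised directly to the aldehyde while the hindered tertiary silyl ether stays (oxidative desilylation), so no free β-hydroxy aldehyde prone to retro-aldol cleavage is formed.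

Step 7
Reactants: 10 (R)-5-methyl-2-[2-(triethylsilyloxy)propan-2-yl]hex-4-enal
Product: 11 (2E,4E,6S)-3,9-dimethyl-6-[2-(triethylsilyloxy)propan-2-yl]deca-2,4,8-trienenitrile
Conditions: (E)-C5 cyanophosphonate (slight excess over base), LiN(SiMe3)2, THF, −78 → 0 °C
Reagents that add atoms: diethyl [(E)-3-cyano-2-methylprop-2-en-1-yl]phosphonate, N#C/C=C(\C)CP(=O)(OCC)OCC
Why: HWE olefination with the vinylogous cyanophosphonate should form C3=C4 with E geometry and bring C4–C7 with the C5 methyl group; the weakly basic stabilised anion should not epimerise the α-centre.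

Step 8
Reactants: 11 (2E,4E,6S)-3,9-dimethyl-6-[2-(triethylsilyloxy)propan-2-yl]deca-2,4,8-trienenitrile
Product: 12 (2E,4E,6S)-3,9-dimethyl-6-[2-(triethylsilyloxy)propan-2-yl]deca-2,4,8-trienal
Conditions: i-Bu2AlH, toluene, −78 °C; then wet SiO2 or aq. KNaC4H4O6
Reagents that add atoms: water, O
Why: partial reduction of the nitrile stops at the N-aluminoaldimine, which is hydrolysed to the aldehyde on work-up; any (2Z)-isomer is removed here.

Step 9
Reactants: 12 (2E,4E,6S)-3,9-dimethyl-6-[2-(triethylsilyloxy)propan-2-yl]deca-2,4,8-trienal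
Product: 13 (2E,4E,6E,8E,10S)-3,7,13-trimethyl-10-[2-(triethylsilyloxy)propan-2-yl]tetradeca-2,4,6,8,12-pentaenenitrile
Conditions: (E)-C5 cyanophosphonate, LiN(SiMe3)2, THF, −78 → 0 °C
Reagents that add atoms: diethyl [(E)-3-cyano-2-methylprop-2-en-1-yl]phosphonate, N#C/C=C(\C)CP(=O)(OCC)OCC
Why: a second HWE olefination should form C7=C8 (E) and bring C8–C11 with the C9 methyl group.

Step 10
Reactants: 13 (2E,4E,6E,8E,10S)-3,7,13-trimethyl-10-[2-(triethylsilyloxy)propan-2-yl]tetradeca-2,4,6,8,12-pentaenenitrile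
Product: 14 (2E,4E,6E,8E,10S)-3,7,13-trimethyl-10-[2-(triethylsilyloxy)propan-2-yl]tetradeca-2,4,6,8,12-pentaenal
Conditions: i-Bu2AlH, toluene, −78 °C; then wet SiO2 or aq. KNaC4H4O6
Reagents that add atoms: water, O
Why: nitrile partial reduction as in step 8 gives the C11 aldehyde.

Step 11
Reactants: 14 (2E,4E,6E,8E,10S)-3,7,13-trimethyl-10-[2-(triethylsilyloxy)propan-2-yl]tetradeca-2,4,6,8,12-pentaenal
Product: 15 (1E,3E,5E,7E,9E,11S)-1-iodo-4,8,14-trimethyl-11-[2-(triethylsilyloxy)propan-2-yl]pentadeca-1,3,5,7,9,13-hexaene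
Conditions: CrCl2, CHI3, THF/1,4-dioxane, 0 °C → rt, dark; used at once
Reagents that add atoms: iodoform, IC(I)I
Why: Takai olefination, in which the gem-dichromium reagent from CHI3 and CrCl2 should convert the aldehyde into the (E)-alkenyl iodide (C11=C12) while leaving the polyene and silyl ether alone.

### Right half (C13–C1')

Step 12
Reactants: 16 2,4,4-trimethylcyclohex-2-en-1-one
Product: 17 2,4,4-trimethylcyclohexa-2,5-dien-1-one
Conditions: DDQ, 1,4-dioxane, reflux
Reagents that add atoms: none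
Why: DDQ dehydrogenation at C5–C6 gives the cross-conjugated dienone, which cannot aromatise because C4 is quaternary.

Step 13
Reactants: 17 2,4,4-trimethylcyclohexa-2,5-dien-1-one
Product: 18 (R)-2,4,4-trimethyl-5-vinylcyclohex-2-en-1-one
Conditions: K[CH2=CHBF3], [Rh(cod)2]BF4 (cat.), (R)-BINAP, toluene/H2O, 100 °C
Reagents that add atoms: potassium vinyltrifluoroborate, [K+].C=C[B-](F)(F)F
Why: Hayashi–Miyaura rhodium-catalysed asymmetric 1,4-addition, in which the vinylrhodium species inserts the unsubstituted C5=C6 enone (the α-methyl enone is far less reactive) and the ligand selects the face, (R)-BINAP being expected to give 5R by analogy with cyclohex-2-enone; this centre becomes C2'.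

Step 14
Reactants: 18 (R)-2,4,4-trimethyl-5-vinylcyclohex-2-en-1-one
Product: 19 (1R,5R)-2,4,4-trimethyl-5-vinylcyclohex-2-en-1-ol (OH cis to vinyl)
Conditions: NaBH4, CeCl3·7H2O, MeOH, −78 → −20 °C
Reagents that add atoms: none
Why: Luche 1,2-reduction, in which hydride should attack the carbonyl from the face opposite the C5 vinyl group and so give the cis-allylic alcohol (the future C4'–O cis to the C2' substituent).

Step 15
Reactants: 19 (1R,5R)-2,4,4-trimethyl-5-vinylcyclohex-2-en-1-ol
Product: 20 tributyl({[(1R,5R)-2,4,4-trimethyl-5-vinylcyclohex-2-en-1-yl]oxy}methyl)stannane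
Conditions: KH, THF, 0 °C; then Bu3SnCH2I, rt
Reagents that add atoms: tributyl(iodomethyl)stannane, CCCC[Sn](CCCC)(CCCC)CI
Why: Williamson etherification of the potassium alkoxide gives the Still–Wittig precursor without touching either stereocentre.

Step 16
Reactants: 20 tributyl({[(1R,5R)-2,4,4-trimethyl-5-vinylcyclohex-2-en-1-yl]oxy}methyl)stannane
Product: 22 [(1R,5R)-2,6,6-trimethyl-5-vinylcyclohex-2-en-1-yl]methanol, via alkoxymethyllithium 21 (not isolated)
Conditions: n-BuLi, THF, −78 → 0 °C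
Reagents that add atoms: butyllithium, [Li]CCCC (in 21 only)
Why: Still–Wittig [2,3]-sigmatropic rearrangement, in which tin–lithium exchange gives the α-alkoxymethyllithium that shifts suprafacially from O–C4' to C6'; the new CH2OH group should therefore lie on the face of the former C–O bond, cis to the C2' vinyl group (6'R), and the alkene moves to C4'=C5'.

Step 17
Reactants: 22 [(1R,5R)-2,6,6-trimethyl-5-vinylcyclohex-2-en-1-yl]methanol
Product: 23 (1R,5R)-2,6,6-trimethyl-5-vinylcyclohex-2-ene-1-carbaldehyde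
Conditions: Dess–Martin periodinane, NaHCO3, CH2Cl2, 0 °C; used at once
Reagents that add atoms: none
Why: buffered Dess–Martin oxidation gives the β,γ-unsaturated aldehyde without acid or base that could epimerise C6' or move the alkene into conjugation.

Step 18
Reactants: 23 (1R,5R)-2,6,6-trimethyl-5-vinylcyclohex-2-ene-1-carbaldehyde
Product: 24 (2E,4E)-3-methyl-5-[(1R,5R)-2,6,6-trimethyl-5-vinylcyclohex-2-en-1-yl]penta-2,4-dienenitrile
Conditions: (E)-C5 cyanophosphonate (slight excess over base), LiN(SiMe3)2, THF, −78 → 0 °C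
Reagents that add atoms: diethyl [(E)-3-cyano-2-methylprop-2-en-1-yl]phosphonate, N#C/C=C(\C)CP(=O)(OCC)OCC
Why: HWE olefination should form C7'=C8' (E) and bring C8'–C11' with the C9' methyl group, addition of the stabilised anion at low temperature being faster than enolisation of the hindered aldehyde.

Step 19
Reactants: 24 (2E,4E)-3-methyl-5-[(1R,5R)-2,6,6-trimethyl-5-vinylcyclohex-2-en-1-yl]penta-2,4-dienenitrile
Product: 26 (2E,4E)-5-[(1R,5R)-5-(2-hydroxyethyl)-2,6,6-trimethylcyclohex-2-en-1-yl]-3-methylpenta-2,4-dienenitrile, via B-alkyl-9-borabicyclononane 25 (not isolated)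
Conditions: 9-BBN, THF, 0 °C → rt; then H2O2, pH 7 phosphate buffer, 0 °C → rt
Reagents that add atoms: hydrogen peroxide, OO; 9-borabicyclo[3.3.1]nonane, B1C2CCCC1CCC2 (in 25 only)
Why: anti-Markovnikov hydroboration with 9-BBN should select the monosubstituted vinyl group over the trisubstituted ring alkene and the conjugated dienenitrile, and neutral peroxide oxidation spares the nitrile.

Step 20
Reactants: 26 (2E,4E)-5-[(1R,5R)-5-(2-hydroxyethyl)-2,6,6-trimethylcyclohex-2-en-1-yl]-3-methylpenta-2,4-dienenitrile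
Product: 27 (2E,4E)-3-methyl-5-[(1R,5R)-2,6,6-trimethyl-5-(2-oxoethyl)cyclohex-2-en-1-yl]penta-2,4-dienenitrile
Conditions: Dess–Martin periodinane, NaHCO3, CH2Cl2, 0 °C → rt
Reagents that add atoms: none
Why: Dess–Martin oxidation of the primary alcohol gives the aldehyde under neutral conditions.

Step 21
Reactants: 27 (2E,4E)-3-methyl-5-[(1R,5R)-2,6,6-trimethyl-5-(2-oxoethyl)cyclohex-2-en-1-yl]penta-2,4-dienenitrile
Product: 28 ethyl (E)-4-{(1R,5R)-5-[(1E,3E)-4-cyano-3-methylbuta-1,3-dien-1-yl]-4,6,6-trimethylcyclohex-3-en-1-yl}-2-methylbut-2-enoate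
Conditions: Ph3P=C(CH3)CO2Et, CH2Cl2, rt → 40 °C
Reagents that add atoms: ethyl 2-(triphenylphosphoranylidene)propanoate, CCOC(=O)C(C)=P(c1ccccc1)(c1ccccc1)c1ccccc1
Why: Wittig olefination with the stabilised ylide should give the (E)-trisubstituted enoate of the side chain and leave the nitrile untouched.

Step 22
Reactants: 28 ethyl (E)-4-{(1R,5R)-5-[(1E,3E)-4-cyano-3-methylbuta-1,3-dien-1-yl]-4,6,6-trimethylcyclohex-3-en-1-yl}-2-methylbut-2-enoate
Product: 29 (2E,4E)-5-{(1R,5R)-5-[(E)-4-hydroxy-3-methylbut-2-en-1-yl]-2,6,6-trimethylcyclohex-2-en-1-yl}-3-methylpenta-2,4-dienal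
Conditions: i-Bu2AlH (excess), CH2Cl2, −78 → −40 °C; then aq. KNaC4H4O6
Reagents that add atoms: water, O
Why: i-Bu2AlH reduces the enoate to the allylic alcohol and the nitrile only to the aldimine (hydrolysed to the aldehyde on work-up), so the two termini should emerge differentiated in one operation.

Step 23
Reactants: 29 (2E,4E)-5-{(1R,5R)-5-[(E)-4-hydroxy-3-methylbut-2-en-1-yl]-2,6,6-trimethylcyclohex-2-en-1-yl}-3-methylpenta-2,4-dienal
Product: 30 tert-butyldimethylsilyl ether of 29
Conditions: t-BuMe2SiCl, imidazole, DMF, 0 °C → rt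
Reagents that add atoms: tert-butyldimethylsilyl chloride, CC(C)(C)[Si](C)(C)Cl
Why: silylation protects the primary allylic alcohol for the later base and hydride steps.

Step 24
Reactants: 30 tert-butyldimethylsilyl ether of 29
Product: 31 (2E,4E,6E,8E)-9-{(1R,5R)-5-[(E)-4-(tert-butyldimethylsilyloxy)-3-methylbut-2-en-1-yl]-2,6,6-trimethylcyclohex-2-en-1-yl}-3,7-dimethylnona-2,4,6,8-tetraenenitrile
Conditions: (E)-C5 cyanophosphonate (slight excess over base), LiN(SiMe3)2, THF, −78 → 0 °C
Reagents that add atoms: diethyl [(E)-3-cyano-2-methylprop-2-en-1-yl]phosphonate, N#C/C=C(\C)CP(=O)(OCC)OCC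
Why: HWE olefination should form C11'=C12' (E) and bring C12'–C15' with the C13' methyl group; keeping the phosphonate in excess over the base protects the doubly allylic C6'–H.

Step 25
Reactants: 31 (2E,4E,6E,8E)-9-{(1R,5R)-5-[(E)-4-(tert-butyldimethylsilyloxy)-3-methylbut-2-en-1-yl]-2,6,6-trimethylcyclohex-2-en-1-yl}-3,7-dimethylnona-2,4,6,8-tetraenenitrile
Product: 32 (2E,4E,6E,8E)-9-{(1R,5R)-5-[(E)-4-(tert-butyldimethylsilyloxy)-3-methylbut-2-en-1-yl]-2,6,6-trimethylcyclohex-2-en-1-yl}-3,7-dimethylnona-2,4,6,8-tetraenal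
Conditions: i-Bu2AlH, toluene, −78 °C; then wet SiO2 or aq. KNaC4H4O6
Reagents that add atoms: water, O
Why: nitrile partial reduction as in step 8 gives the C15' aldehyde.

Step 26
Reactants: 33 1-bromobut-2-yne
Product: 34 diethyl but-2-yn-1-ylphosphonate
Conditions: P(OEt)3, neat, 120 °C
Reagents that add atoms: triethyl phosphite, CCOP(OCC)OCC
Why: Michaelis–Arbuzov reaction of the propargylic bromide gives the phosphonate that carries C15, C14, C13 and the C13 methyl group.

Step 27
Reactants: 32 (2E,4E,6E,8E)-9-{(1R,5R)-5-[(E)-4-(tert-butyldimethylsilyloxy)-3-methylbut-2-en-1-yl]-2,6,6-trimethylcyclohex-2-en-1-yl}-3,7-dimethylnona-2,4,6,8-tetraenal; 34 diethyl but-2-yn-1-ylphosphonate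
Product: 35 tert-butyl{[(E)-4-{(1R,5R)-5-[(1E,3E,5E,7E,9E)-3,7-dimethyltrideca-1,3,5,7,9-pentaen-11-yn-1-yl]-4,6,6-trimethylcyclohex-3-en-1-yl}-2-methylbut-2-en-1-yl]oxy}dimethylsilane
Conditions: 34, LiN(SiMe3)2, THF, −78 °C; then 32, −78 → 0 °C
Reagents that add atoms: none
Why: HWE olefination with the propargylic phosphonate should give the (E)-enyne at C15'=C15 and install the CH3–C13≡C14 cap needed for the key step.

### Union and end game

Step 28
Reactants: 35 methyl-capped polyenyne (right half); 15 pentaenyl iodide (left half)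
Product: 38 bis-silyl ether of the target (Et3Si on the C1 oxygen and t-BuMe2Si on the side-chain oxygen), via alkenylzirconocene chloride 36 (not isolated), via alkenylzinc chloride 37 (not isolated)
Conditions: 35, Cp2Zr(H)Cl (slight excess), THF, 0 °C → rt, dark; ZnCl2, THF, 0 °C; then 15, Pd(PPh3)4 (cat.), rt, dark
Reagents that add atoms: chlorobis(cyclopentadienyl)hydridozirconium, [H][Zr](Cl)(C1C=CC=C1)C1C=CC=C1 (in 36 only); zinc chloride, Cl[Zn]Cl (in 37 only)
Why: Cp2Zr(H)Cl adds H and Zr syn across C13≡C14 with Zr on C13 (the carbon that carries only CH3) and H on C14 to give the (E)-alkenylzirconocene 36; ZnCl2 exchanges Zr for Zn (37), and zerovalent palladium inserts into the C12–I bond of 15, transmetalates with 37 and reductively eliminates to form C12–C13 with retention at both alkenes. The closest known reaction type is the one-pot alkyne hydrozirconation and ZnCl2-assisted Negishi alkenyl–alkenyl coupling used for stereodefined dienes and conjugated polyenes, α-branched alkenylzirconocenes included. No ring is closed and no stereocentre is created; the new stereo-element is the trisubstituted (E)-C13=C14 alkene, fixed by the syn mode of H–Zr addition and by the stereoretentive coupling, while the (E)-C11=C12 geometry of 15 is carried over. The step needs regioselectivity (Zr at C13, not C14) and chemoselectivity (the alkyne before the polyene and the two isolated trisubstituted alkenes); the size difference between methyl and polyenyl, equilibration of regioisomers by the small excess of Cp2Zr(H)Cl, and the absence of any terminal alkene in 35 should secure both. The silyl ethers keep both hydroxyl groups from quenching Zr–H or the organozinc, and the iodide is added only after the hydride has been consumed. In this one operation the two halves are joined, the last trisubstituted alkene is set and the full conjugated undecaene is completed from a partner that carried nothing more than a CH3–C≡C cap.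

Step 29
Reactants: 38 bis-silyl ether of the target
Product: 39 target CNP0409952.1, (2S,2'R,6'R)
Conditions: Bu4NF, AcOH, THF, 0 °C → rt, dark
Reagents that add atoms: none
Why: fluoride-mediated desilylation should remove both silyl ethers without acid that could ionise the allylic or tertiary alcohols, and no stereocentre or alkene is touched.

## Compound list

1 | (R)-4-benzyloxazolidin-2-one | O=C1N[C@H](Cc2ccccc2)CO1 | starting material
2 | 5-methylhex-4-enoic acid | CC(C)=CCCC(=O)O | starting material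
3 | 5-methylhex-4-enoic pivalic anhydride | CC(C)=CCCC(=O)OC(=O)C(C)(C)C | intermediate (not isolated)
4 | (R)-4-benzyl-3-(5-methylhex-4-enoyl)oxazolidin-2-one | CC(C)=CCCC(=O)N1[C@H](Cc2ccccc2)COC1=O | intermediate
5 | trichlorotitanium (Z)-enolate of 4 | CC(C)=CC/C=C(\O[Ti](Cl)(Cl)Cl)N1[C@H](Cc2ccccc2)COC1=O | intermediate (not isolated)
6 | (R)-4-benzyl-3-[(S)-2-(hydroxymethyl)-5-methylhex-4-enoyl]oxazolidin-2-one | CC(C)=CC[C@@H](CO)C(=O)N1[C@H](Cc2ccccc2)COC1=O | intermediate
7 | methyl (S)-2-(hydroxymethyl)-5-methylhex-4-enoate | CC(C)=CC[C@@H](CO)C(=O)OC | intermediate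
8 | (S)-3-methyl-2-(3-methylbut-2-en-1-yl)butane-1,3-diol | CC(C)=CC[C@@H](CO)C(C)(C)O | intermediate
9 | triethyl{[(S)-3-methyl-2-(3-methylbut-2-en-1-yl)-3-(triethylsilyloxy)butyl]oxy}silane | CC(C)=CC[C@@H](CO[Si](CC)(CC)CC)C(C)(C)O[Si](CC)(CC)CC | intermediate
10 | (R)-5-methyl-2-[2-(triethylsilyloxy)propan-2-yl]hex-4-enal | CC(C)=CC[C@@H](C=O)C(C)(C)O[Si](CC)(CC)CC | intermediate
11 | (2E,4E,6S)-3,9-dimethyl-6-[2-(triethylsilyloxy)propan-2-yl]deca-2,4,8-trienenitrile | CC(C)=CC[C@@H](/C=C/C(C)=C/C#N)C(C)(C)O[Si](CC)(CC)CC | intermediate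
12 | (2E,4E,6S)-3,9-dimethyl-6-[2-(triethylsilyloxy)propan-2-yl]deca-2,4,8-trienal | CC(C)=CC[C@@H](/C=C/C(C)=C/C=O)C(C)(C)O[Si](CC)(CC)CC | intermediate
13 | (2E,4E,6E,8E,10S)-3,7,13-trimethyl-10-[2-(triethylsilyloxy)propan-2-yl]tetradeca-2,4,6,8,12-pentaenenitrile | CC(C)=CC[C@@H](/C=C/C(C)=C/C=C/C(C)=C/C#N)C(C)(C)O[Si](CC)(CC)CC | intermediate
14 | (2E,4E,6E,8E,10S)-3,7,13-trimethyl-10-[2-(triethylsilyloxy)propan-2-yl]tetradeca-2,4,6,8,12-pentaenal | CC(C)=CC[C@@H](/C=C/C(C)=C/C=C/C(C)=C/C=O)C(C)(C)O[Si](CC)(CC)CC | intermediate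
15 | (1E,3E,5E,7E,9E,11S)-1-iodo-4,8,14-trimethyl-11-[2-(triethylsilyloxy)propan-2-yl]pentadeca-1,3,5,7,9,13-hexaene (left half, C1–C12) | CC(C)=CC[C@@H](/C=C/C(C)=C/C=C/C(C)=C/C=C/I)C(C)(C)O[Si](CC)(CC)CC | intermediate
16 | 2,4,4-trimethylcyclohex-2-en-1-one | CC1=CC(C)(C)CCC1=O | starting material
17 | 2,4,4-trimethylcyclohexa-2,5-dien-1-one | CC1=CC(C)(C)C=CC1=O | intermediate
18 | (R)-2,4,4-trimethyl-5-vinylcyclohex-2-en-1-one | CC1=CC(C)(C)[C@@H](C=C)CC1=O | intermediate
19 | (1R,5R)-2,4,4-trimethyl-5-vinylcyclohex-2-en-1-ol (cis) | CC1=CC(C)(C)[C@@H](C=C)C[C@H]1O | intermediate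
20 | tributyl({[(1R,5R)-2,4,4-trimethyl-5-vinylcyclohex-2-en-1-yl]oxy}methyl)stannane | CC1=CC(C)(C)[C@@H](C=C)C[C@H]1OC[Sn](CCCC)(CCCC)CCCC | intermediate
21 | ({[(1R,5R)-2,4,4-trimethyl-5-vinylcyclohex-2-en-1-yl]oxy}methyl)lithium | CC1=CC(C)(C)[C@@H](C=C)C[C@H]1OC[Li] | intermediate (not isolated)
22 | [(1R,5R)-2,6,6-trimethyl-5-vinylcyclohex-2-en-1-yl]methanol (CH2OH cis to vinyl) | OC[C@@H]1C(C)=CC[C@H](C=C)C1(C)C | intermediate
23 | (1R,5R)-2,6,6-trimethyl-5-vinylcyclohex-2-ene-1-carbaldehyde | O=C[C@@H]1C(C)=CC[C@H](C=C)C1(C)C | intermediate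
24 | (2E,4E)-3-methyl-5-[(1R,5R)-2,6,6-trimethyl-5-vinylcyclohex-2-en-1-yl]penta-2,4-dienenitrile | N#C/C=C(C)/C=C/[C@@H]1C(C)=CC[C@H](C=C)C1(C)C | intermediate
25 | B-alkyl-9-borabicyclo[3.3.1]nonane adduct of 24 (boron on the terminal carbon of the former vinyl group) | N#C/C=C(C)/C=C/[C@@H]1C(C)=CC[C@H](CCB2C3CCCC2CCC3)C1(C)C | intermediate (not isolated)
26 | (2E,4E)-5-[(1R,5R)-5-(2-hydroxyethyl)-2,6,6-trimethylcyclohex-2-en-1-yl]-3-methylpenta-2,4-dienenitrile | N#C/C=C(C)/C=C/[C@@H]1C(C)=CC[C@H](CCO)C1(C)C | intermediate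
27 | (2E,4E)-3-methyl-5-[(1R,5R)-2,6,6-trimethyl-5-(2-oxoethyl)cyclohex-2-en-1-yl]penta-2,4-dienenitrile | N#C/C=C(C)/C=C/[C@@H]1C(C)=CC[C@H](CC=O)C1(C)C | intermediate
28 | ethyl (E)-4-{(1R,5R)-5-[(1E,3E)-4-cyano-3-methylbuta-1,3-dien-1-yl]-4,6,6-trimethylcyclohex-3-en-1-yl}-2-methylbut-2-enoate | N#C/C=C(C)/C=C/[C@@H]1C(C)=CC[C@H](C/C=C(\C)C(=O)OCC)C1(C)C | intermediate
29 | (2E,4E)-5-{(1R,5R)-5-[(E)-4-hydroxy-3-methylbut-2-en-1-yl]-2,6,6-trimethylcyclohex-2-en-1-yl}-3-methylpenta-2,4-dienal | O=C/C=C(C)/C=C/[C@@H]1C(C)=CC[C@H](C/C=C(\C)CO)C1(C)C | intermediate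
30 | tert-butyldimethylsilyl ether of 29 | O=C/C=C(C)/C=C/[C@@H]1C(C)=CC[C@H](C/C=C(\C)CO[Si](C)(C)C(C)(C)C)C1(C)C | intermediate
31 | (2E,4E,6E,8E)-9-{(1R,5R)-5-[(E)-4-(tert-butyldimethylsilyloxy)-3-methylbut-2-en-1-yl]-2,6,6-trimethylcyclohex-2-en-1-yl}-3,7-dimethylnona-2,4,6,8-tetraenenitrile | N#C/C=C(C)/C=C/C=C(C)/C=C/[C@@H]1C(C)=CC[C@H](C/C=C(\C)CO[Si](C)(C)C(C)(C)C)C1(C)C | intermediate
32 | (2E,4E,6E,8E)-9-{(1R,5R)-5-[(E)-4-(tert-butyldimethylsilyloxy)-3-methylbut-2-en-1-yl]-2,6,6-trimethylcyclohex-2-en-1-yl}-3,7-dimethylnona-2,4,6,8-tetraenal | O=C/C=C(C)/C=C/C=C(C)/C=C/[C@@H]1C(C)=CC[C@H](C/C=C(\C)CO[Si](C)(C)C(C)(C)C)C1(C)C | intermediate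
33 | 1-bromobut-2-yne | CC#CCBr | starting material
34 | diethyl but-2-yn-1-ylphosphonate | CC#CCP(=O)(OCC)OCC | intermediate
35 | tert-butyl{[(E)-4-{(1R,5R)-5-[(1E,3E,5E,7E,9E)-3,7-dimethyltrideca-1,3,5,7,9-pentaen-11-yn-1-yl]-4,6,6-trimethylcyclohex-3-en-1-yl}-2-methylbut-2-en-1-yl]oxy}dimethylsilane (right half, C13–C1') | CC#C/C=C/C=C(C)/C=C/C=C(C)/C=C/[C@@H]1C(C)=CC[C@H](C/C=C(\C)CO[Si](C)(C)C(C)(C)C)C1(C)C | intermediate
36 | (E)-alkenylzirconocene chloride from 35 (Cp2ZrCl on C13, H on C14) | Cl[Zr](C1C=CC=C1)(C1C=CC=C1)/C(C)=C/C=C/C=C(C)/C=C/C=C(C)/C=C/[C@@H]1C(C)=CC[C@H](C/C=C(\C)CO[Si](C)(C)C(C)(C)C)C1(C)C | intermediate (not isolated)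
37 | (E)-alkenylzinc chloride from 36 (ZnCl on C13) | Cl[Zn]/C(C)=C/C=C/C=C(C)/C=C/C=C(C)/C=C/[C@@H]1C(C)=CC[C@H](C/C=C(\C)CO[Si](C)(C)C(C)(C)C)C1(C)C | intermediate (not isolated)
38 | bis-silyl ether of the target (C1–OSiEt3; side-chain CH2OSi(t-Bu)Me2; all-E; 2S,2'R,6'R) | CC(C)=CC[C@@H](/C=C/C(C)=C/C=C/C(C)=C/C=C/C(C)=C/C=C/C=C(C)/C=C/C=C(C)/C=C/[C@@H]1C(C)=CC[C@H](C/C=C(\C)CO[Si](C)(C)C(C)(C)C)C1(C)C)C(C)(C)O[Si](CC)(CC)CC | intermediate
39 | CNP0409952.1, (2S,2'R,6'R), all-E | CC(C)=CC[C@@H](/C=C/C(C)=C/C=C/C(C)=C/C=C/C(C)=C/C=C/C=C(C)/C=C/C=C(C)/C=C/[C@@H]1C(C)=CC[C@H](C/C=C(\C)CO)C1(C)C)C(C)(C)O | target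

## Step count and risks

Total steps: 29. Longest linear sequence: 17 steps (steps 12–25, 27, 28 and 29, from 16).

**Step 28.** The Zr–H addition may place Zr on C14 instead of C13 or attack the polyene, or the hindered α-methyl alkenylzinc may transmetalate so slowly that the iodide decomposes. The fallback fixes the C13=C14 geometry before the union. It sets out from aldehyde 32 and iodide 15. Ethyl but-2-ynoate is stannylcuprated (Bu3SnLi, CuBr·SMe2, THF, −78 °C, MeOH quench; syn addition) to ethyl (E)-3-(tributylstannyl)but-2-enoate F1. Reduction with i-Bu2AlH gives (E)-3-(tributylstannyl)but-2-en-1-ol F2, and CBr4/PPh3 gives (E)-(4-bromobut-2-en-2-yl)tributylstannane F3. Displacement with NaP(O)(OEt)2 gives diethyl [(E)-3-(tributylstannyl)but-2-en-1-yl]phosphonate F4. HWE olefination of 32 with lithiated F4 gives the C13 tributylstannane of the right half F5. Stille coupling of F5 with 15 (Pd(PPh3)4, CuI, CsF, DMF) comes back to the route at 38.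

**Step 13.** Insertion at the neopentyl β-carbon may be slow or poorly face-selective, and the vinyl donor may be lost by protodeboronation or oligomerisation. The fallback gives up catalytic control for a resolution and sets out from 17. Copper-catalysed 1,4-addition of vinylmagnesium bromide (CuBr·SMe2, Me3SiCl, THF, −78 °C, then dilute acid) gives rac-2,4,4-trimethyl-5-vinylcyclohex-2-en-1-one F6. Luche reduction gives rac-cis-2,4,4-trimethyl-5-vinylcyclohex-2-en-1-ol F7. Lipase-catalysed acylation with vinyl acetate (Candida antarctica lipase B or Burkholderia cepacia lipase) is expected to acylate the (1R)-alcohol, the usual preference for cyclic secondary allylic alcohols, giving (1R,5R)-2,4,4-trimethyl-5-vinylcyclohex-2-en-1-yl acetate F8. F8 is separated from the unreacted (1S,5S)-alcohol and methanolysed (K2CO3, MeOH), which comes back to the route at 19.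

**Step 16.** The [2,3]-shift needs the conformer with the C4'–O bond pseudo-axial, which puts the cis C2' vinyl group axial as well; the carbanion 21 may then undergo [1,2]-shift or protonation instead. The fallback replaces the suprafacial shift by an antarafacial substitution on the epimeric ester and sets out from 19. Mitsunobu inversion with pyridine-2-carboxylic acid (PPh3, DIAD) gives (1S,5R)-2,4,4-trimethyl-5-vinylcyclohex-2-en-1-yl pyridine-2-carboxylate F9. Copper-mediated anti-SN2' substitution with (i-PrO)Me2SiCH2MgCl and CuBr·SMe2 enters C6' anti to the leaving group, that is cis to the vinyl group, and moves the alkene to C4'=C5'. This gives isopropoxydimethyl{[(1R,5R)-2,6,6-trimethyl-5-vinylcyclohex-2-en-1-yl]methyl}silane F10. Tamao–Fleming oxidation (H2O2, KF, KHCO3, THF/MeOH) comes back to the route at 22.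

Further compounds

F1 | step 28 | ethyl (E)-3-(tributylstannyl)but-2-enoate | CCOC(=O)/C=C(\C)[Sn](CCCC)(CCCC)CCCC
F2 | step 28 | (E)-3-(tributylstannyl)but-2-en-1-ol | OC/C=C(\C)[Sn](CCCC)(CCCC)CCCC
F3 | step 28 | (E)-(4-bromobut-2-en-2-yl)tributylstannane | BrC/C=C(\C)[Sn](CCCC)(CCCC)CCCC
F4 | step 28 | diethyl [(E)-3-(tributylstannyl)but-2-en-1-yl]phosphonate | CCOP(=O)(OCC)C/C=C(\C)[Sn](CCCC)(CCCC)CCCC
F5 | step 28 | C13 tributylstannane of the right half (Bu3Sn on C13, E at C13=C14) | CCCC[Sn](CCCC)(CCCC)/C(C)=C/C=C/C=C(C)/C=C/C=C(C)/C=C/[C@@H]1C(C)=CC[C@H](C/C=C(\C)CO[Si](C)(C)C(C)(C)C)C1(C)C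
F6 | step 13 | rac-2,4,4-trimethyl-5-vinylcyclohex-2-en-1-one | CC1=CC(C)(C)[C@@H](C=C)CC1=O.CC1=CC(C)(C)[C@H](C=C)CC1=O
F7 | step 13 | rac-cis-2,4,4-trimethyl-5-vinylcyclohex-2-en-1-ol | CC1=CC(C)(C)[C@@H](C=C)C[C@H]1O.CC1=CC(C)(C)[C@H](C=C)C[C@@H]1O
F8 | step 13 | (1R,5R)-2,4,4-trimethyl-5-vinylcyclohex-2-en-1-yl acetate | CC1=CC(C)(C)[C@@H](C=C)C[C@H]1OC(C)=O
F9 | step 16 | (1S,5R)-2,4,4-trimethyl-5-vinylcyclohex-2-en-1-yl pyridine-2-carboxylate | CC1=CC(C)(C)[C@@H](C=C)C[C@@H]1OC(=O)c1ccccn1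
F10 | step 16 | isopropoxydimethyl{[(1R,5R)-2,6,6-trimethyl-5-vinylcyclohex-2-en-1-yl]methyl}silane | CC(C)O[Si](C)(C)C[C@@H]1C(C)=CC[C@H](C=C)C1(C)C
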